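The target is dissected into two molecules of one achiral monomer, a cyclohexa-1,3-diene butenolide, joined through C6=C7 of unit A and C3a'=C7a' of unit B. Ring A (C3a, C4, C5, C6, C7, C7a) is the retron of a [3+3] Michael–Wittig annulation: the γ-carbon of a vinylogous acyl phosphorus ylide (future C3a) adds to a three-carbon enal at C4, and the ylide carbon (C7) then olefinates the aldehyde (C6). One operation thus forges C3a–C4 and C6–C7 and sets the diene. The C6=C7 π bond is later spent in a head-to-tail [2+2] photocycloaddition that builds the cyclobutane and all four stereocentres.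

Key step: step 3

Remark on numbering: phthalide numbering is used in each half (C1 lactone carbonyl, C3 butylidene-bearing carbon, C3a/C7a ring-fusion carbons, C4–C7 carbocycle); primes mark unit B, whose C3a' and C7a' are the two quaternary cyclobutane carbons.

Step 1
Reactants: 1 hexan-2-one, 2 methyl pyruvate
Product: 6 methyl (E)-2-methyl-4-oxooct-2-enoate, via lithium enolate 3 (not isolated), via lithium aldolate 4 (not isolated), via aldol acetate 5 (not isolated)
Conditions: LiN(iPr)2, THF, −78 °C; 2, −78 °C; Ac2O, −78 to 0 °C; DBU, rt
Reagents that add atoms: none
Why: Kinetic deprotonation of 1 at the methyl group and aldol addition to the keto carbonyl of 2, acetylation of the tertiary aldolate and DBU-mediated E1cB elimination (aldol condensation) should give the E enone ester 6; the stereocentre of 5 is lost and the alkene geometry is of no consequence later.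

Step 2
Reactants: 6 methyl (E)-2-methyl-4-oxooct-2-enoate
Product: 7 methyl (Z)-2-(bromomethyl)-4-oxooct-2-enoate
Conditions: NBS, AIBN (cat.), PhCF3, 80 °C
Reagents that add atoms: N-bromosuccinimide, O=C1CCC(=O)N1Br
Why: Wohl–Ziegler bromination should select the allylic methyl group, whose radical is delocalised over the enone and the ester, and any transposed secondary bromide converges to the same phosphonium salt by SN2′ attack in step 3; no stereocentre is formed.

Step 3
Reactants: 7 methyl (Z)-2-(bromomethyl)-4-oxooct-2-enoate, 8 acrolein
Product: 12 methyl 2-pentanoylcyclohexa-1,5-diene-1-carboxylate, via phosphonium bromide 9 (not isolated), via vinylogous ylide 10 (not isolated), via aldehyde ylide 11 (not isolated)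
Conditions: PPh3, MeCN, rt; then K2CO3, 8, O-trimethylsilyl diphenylprolinol (20 mol%), CHCl3, 0 to 40 °C
Reagents that add atoms: none
Why: Deprotonation of 9 gives ylide 10, which is vinylogously stabilised by the C3 ketone, so its γ-carbon (C3a, α to the ketone) is the soft nucleophilic site and adds 1,4 to the iminium ion formed from acrolein and the secondary amine (bond C3a–C4); proton loss from C3a then re-forms a ylide (11) whose carbon C7 olefinates the liberated aldehyde C6 intramolecularly with loss of Ph3P=O (bond C6=C7). The closest known reaction type is the tandem Michael addition/intramolecular Wittig [3+3] annulation of allylic (vinylogous ester) phosphorus ylides with α,β-unsaturated carbonyl compounds to cyclohexa-1,3-dienes, together with the amine-catalysed Michael–Wittig annulation of stabilised ylides with enals. Ring A closes in the Wittig step as a six-membered ring by attack of the ylide carbon on the exocyclic C=O of the tethered aldehyde (6-exo-trig addition, then collapse of the oxaphosphetane). No stereocentre is formed: the C3a stereocentre of the Michael adduct is erased when the ylide re-forms, and diene 12 is achiral. The step needs 1,4- over 1,2-addition to the enal and γ- over α-attack of the ylide; iminium activation of acrolein and the low carbonyl reactivity of the doubly stabilised ylide should secure the first, and the enolate character at C3a (C7 carries the bulky phosphonium group and its adduct cannot close a ring) the second. The positions of both ring double bonds (C3a=C7a and C6=C7) are fixed by the mechanism and not by equilibration.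

Step 4
Reactants: 12 methyl 2-pentanoylcyclohexa-1,5-diene-1-carboxylate
Product: 15 (Z)-ligustilide, via lithium carboxylate 13 (not isolated), via hydroxylactone 14 (not isolated)
Conditions: LiOH, THF/H2O, 0 °C; 1 M HCl; then TsOH·H2O (cat.), PhMe, 60 °C, argon
Reagents that add atoms: lithium hydroxide, [Li+].[OH-]
Why: Saponification assisted by the neighbouring ketone gives the keto carboxylate, which closes to hydroxylactone 14 on acidification, and acid-catalysed dehydration, possible only toward C8, should give the thermodynamically preferred Z enol lactone (enol lactonisation of a γ-keto acid), which sets the Z butylidene geometry.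

Step 5
Reactants: 15 (Z)-ligustilide (two molecules)
Product: 16 (6S,7R,3a'R,7a'S)-(Z,Z')-6.7a',7.3a'-diligustilide (target)
Conditions: AlBr3-activated oxazaborolidine from (S)-α,α-bis(3,5-dimethylphenyl)-2-pyrrolidinemethanol and 2,4,6-trifluorophenylboronic acid (50 mol%), CH2Cl2, −75 °C, hν (405 nm LED)
Reagents that add atoms: none
Why: Proposed new method: the Lewis acid binds the lactone carbonyl of one molecule of 15 and shifts its absorption to the visible, so that only the complex is excited and its triplet enoate adds through the α,β-bond C3a'=C7a' to the least hindered alkene of an unbound molecule, the cis-disubstituted C6=C7. Head-to-tail bonding (terminus C6 to the α-carbon C7a', vinyl-bearing C7 to the β-carbon C3a', through a 1,4-diradical that is allylic at C7) is the orientation usual for triplet enone–alkene photocycloadditions. Both rings of unit B and ring A must end cis-fused on the cyclobutane, and ring A is expected to stack over the flat butenolide of unit B with antiparallel lactone dipoles, which places ring A and lactone B on one cyclobutane face and H6/H7 on the other. The aryl groups of the oxazaborolidine should shield one face of C3a'=C7a' so that the 6S,7R,3a'R,7a'S enantiomer forms. The closest known reaction types are the enantioselective [2+2] photocycloadditions of cyclic enones and coumarins catalysed by AlBr3-activated chiral oxazaborolidines and the uncatalysed [2+2] photodimerisation of alkylidene phthalides; a crossed dimerisation of a dienyl butenolide under such catalysis has not been shown.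

Compound list
1 | hexan-2-one | CCCCC(C)=O | starting material
2 | methyl pyruvate (methyl 2-oxopropanoate) | CC(=O)C(=O)OC | starting material
3 | lithium hex-1-en-2-olate (kinetic enolate of 1) | [Li+].[O-]C(=C)CCCC | intermediate
4 | lithium aldolate of 1 and 2 (lithium 1-methoxy-2-methyl-1,4-dioxooctan-2-olate, racemic) | [Li+].CCCCC(=O)CC(C)([O-])C(=O)OC | intermediate
5 | methyl 2-acetoxy-2-methyl-4-oxooctanoate (racemic) | CCCCC(=O)CC(C)(OC(C)=O)C(=O)OC | intermediate
6 | methyl (E)-2-methyl-4-oxooct-2-enoate | CCCCC(=O)/C=C(\C)C(=O)OC | intermediate
7 | methyl (Z)-2-(bromomethyl)-4-oxooct-2-enoate | CCCCC(=O)/C=C(\CBr)C(=O)OC | intermediate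
8 | acrolein (prop-2-enal) | C=CC=O | starting material
9 | [(Z)-2-(methoxycarbonyl)-4-oxooct-2-enyl]triphenylphosphonium bromide | CCCCC(=O)/C=C(\C[P+](c1ccccc1)(c1ccccc1)c1ccccc1)C(=O)OC.[Br-] | intermediate
10 | methyl (2Z)-4-oxo-2-[(triphenyl-λ5-phosphanylidene)methyl]oct-2-enoate (vinylogous acyl ylide) | CCCCC(=O)/C=C(\C=P(c1ccccc1)(c1ccccc1)c1ccccc1)C(=O)OC | intermediate
11 | methyl (2E)-6-oxo-3-pentanoyl-2-[(triphenyl-λ5-phosphanylidene)methyl]hex-2-enoate (formylethyl chain cis to the ylide carbon) | CCCCC(=O)/C(CCC=O)=C(/C=P(c1ccccc1)(c1ccccc1)c1ccccc1)C(=O)OC | intermediate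
12 | methyl 2-pentanoylcyclohexa-1,5-diene-1-carboxylate | CCCCC(=O)C1=C(C(=O)OC)C=CCC1 | intermediate
13 | lithium 2-pentanoylcyclohexa-1,5-diene-1-carboxylate | [Li+].CCCCC(=O)C1=C(C([O-])=O)C=CCC1 | intermediate
14 | 3-butyl-3-hydroxy-4,5-dihydro-2-benzofuran-1(3H)-one (racemic hydroxylactone, ring tautomer of the keto acid) | CCCCC1(O)OC(=O)C2=C1CCC=C2 | intermediate
15 | (Z)-ligustilide, (3Z)-3-butylidene-4,5-dihydro-2-benzofuran-1(3H)-one | CCC/C=C1\OC(=O)C2=C1CCC=C2 | intermediate
16 | (6S,7R,3a'R,7a'S)-(Z,Z')-6.7a',7.3a'-diligustilide: cyclobutane C6–C7–C3a'–C7a' with bonds C6–C7a' and C7–C3a'; ring A and the lactone of unit B on one face, H6, H7 and the carbocycle of unit B on the other | CCC/C=C1\OC(=O)C2=C1CC[C@H]1[C@@H]2[C@]23CCC=C[C@]12C(=O)O/C3=C\CCC | target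

Total step count: 5
Longest linear sequence: 5 steps (from hexan-2-one)

Steps most likely to fail

1. Step 5 (Proposed new method). What may go wrong:
- head-to-head instead of head-to-tail bonding;
- engagement of the butylidene or C6'=C7' alkene instead of C3a'=C7a';
- Z/E photoisomerisation of the butylidene group;
- weak facial discrimination by the catalyst (if the sense of induction is opposite, the catalyst from the (R)-amino alcohol is used);
- Lewis-acid-induced decomposition of the enol lactone.

Fallback, from 15 back to 16: the catalyst is omitted and 15 is photodimerised in the known, uncatalysed way of alkylidene phthalides (concentrated solution or neat film, 350–365 nm, argon). The head-to-tail cyclobutane dimer then forms as the racemate, that is 16 together with (6R,7S,3a'S,7a'R)-diligustilide F1. It is separated from the other dimers by HPLC and resolved by preparative chromatography on a chiral stationary phase to give 16.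

2. Step 3 (key step). What may go wrong: direct olefination of acrolein at the aldehyde before conjugate addition, attack through the phosphorus-bearing carbon, or polymerisation of acrolein under the basic conditions.

Fallback, from 7 back to 12: ylide 10 is made as in step 3 and, without the amine catalyst, is allowed to olefinate acrolein at the aldehyde (Wittig reaction) to give methyl (2E)-2-[(1E)-buta-1,3-dienyl]-4-oxooct-2-enoate F2. Irradiation at 350 nm equilibrates the central alkene to methyl (2E)-2-[(1Z)-buta-1,3-dienyl]-4-oxooct-2-enoate F3. On heating in toluene F3 should undergo disrotatory 6π electrocyclisation (forming C3a–C4) to methyl 6-pentanoylcyclohexa-1,3-diene-1-carboxylate F4. DBU then moves the diene into conjugation with the ketone to give 12.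

3. Step 2. What may go wrong: ionic bromination at C5 next to the ketone (catalysed by traces of HBr), or double bromination of the allylic position.

Fallback, from 1 back to 7: 1 is brominated at the methyl group (Br2, MeOH) to 1-bromohexan-2-one F5. With PPh3 this gives (2-oxohexyl)triphenylphosphonium bromide F6, and aqueous NaOH then gives the stabilised ylide 1-(triphenyl-λ5-phosphanylidene)hexan-2-one F7. Wittig olefination of commercial methyl 3-bromo-2-oxopropanoate with F7 should give 7 directly, so that no allylic bromination is needed.

Further compounds
F1 | step 5 | (6R,7S,3a'S,7a'R)-(Z,Z')-6.7a',7.3a'-diligustilide (enantiomer of 16) | CCC/C=C1\OC(=O)C2=C1CC[C@@H]1[C@H]2[C@@]23CCC=C[C@@]12C(=O)O/C3=C\CCC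
F2 | step 3 | methyl (2E)-2-[(1E)-buta-1,3-dienyl]-4-oxooct-2-enoate | CCCCC(=O)/C=C(\C=C\C=C)C(=O)OC
F3 | step 3 | methyl (2E)-2-[(1Z)-buta-1,3-dienyl]-4-oxooct-2-enoate | CCCCC(=O)/C=C(\C=C/C=C)C(=O)OC
F4 | step 3 | methyl 6-pentanoylcyclohexa-1,3-diene-1-carboxylate (racemic) | CCCCC(=O)C1CC=CC=C1C(=O)OC
F5 | step 2 | 1-bromohexan-2-one | BrCC(=O)CCCC
F6 | step 2 | (2-oxohexyl)triphenylphosphonium bromide | CCCCC(=O)C[P+](c1ccccc1)(c1ccccc1)c1ccccc1.[Br-]
F7 | step 2 | 1-(triphenyl-λ5-phosphanylidene)hexan-2-one | CCCCC(=O)C=P(c1ccccc1)(c1ccccc1)c1ccccc1
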